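**Plan**

Numbering is that of the benzofuran-2(3H)-one core of the target (O1, C2, C3, C3a, C4–C7, C7a). Retrosynthetic cuts, in order: O1–C7a (lactone ring B, oxidative), C3–C3a (vinyl–aryl cross-coupling), C5–acyl (directed metalation/acylation), C2–C3 (acetylide carboxylation).
Forward: ring A is bought complete and made into ketal-protected 4-methoxycatechol. The dihydrocinnamoyl chain goes on at the carbon between two oxygens, iodine goes para to the future C6–O, and the cinnamate unit is joined there. Acetonide and tert-butyl ester then leave together, and ring B closes in the last step.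
Enabling feature: the C6–OH/C7–OH catechol of ring A lies next to C7a, and C4–OMe is para to C7–O. Two-electron oxidation gives a 4-methoxy-ortho-quinone in which C7a, the only H-bearing ring carbon, ends the dienone C6(=O)–C5=C4–C3a=C7a, which the C5 acyl group also activates. The carboxyl oxygen on C3 sits 1,5 to C7a.
The event joins two nucleophilic centres (carboxyl O and an electron-rich arene carbon) by oxidative polarity reversal. It installs the fourth ring oxygen already differentiated as the lactone, and enolisation returns the free catechol of the target, so nothing needs deprotection afterwards.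
Stereochemistry: the only element is the C3=CH(Ph) alkene. Syn-hydrostannation places tin trans to phenyl, the coupling proceeds with retention, and the Z form is also the stable one in the lactone because C4–OMe repels the phenyl ring.

Key step: step 10

Remark: compounds 14–16 keep the target numbering for corresponding atoms. The names of 4 and 7–9 use 1,3-benzodioxole numbering.

**Step 1**
Reactants: 1 2-hydroxy-4-methoxybenzaldehyde
Product: 3 4-methoxybenzene-1,2-diol, via aryl formate 2 (not isolated)
Conditions: 30% aq H2O2 (1.1 equiv), NaOH (1.05 equiv), H2O/THF, 0 °C to rt, N2; then dilute HCl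
Reagents that add atoms: hydrogen peroxide, OO
Why: Dakin oxidation, in which hydroperoxide adds to the ortho-hydroxy aldehyde, the electron-rich aryl group migrates to oxygen and the formate is saponified in the flask, is the standard passage from salicylaldehydes to catechols.

**Step 2**
Reactants: 3 4-methoxybenzene-1,2-diol
Product: 4 5-methoxy-2,2-dimethyl-1,3-benzodioxole
Conditions: 2,2-dimethoxypropane (3 equiv), TsOH·H2O (cat.), toluene, reflux, MeOH trapped on 4 Å sieves (Soxhlet)
Reagents that add atoms: 2,2-dimethoxypropane, COC(C)(C)OC
Why: Acid-catalysed transketalisation of a catechol, driven by removal of methanol, gives a ketal that tolerates n-BuLi, NIS and the coupling and later leaves under protic acid that does not touch an aryl methyl ether.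

**Step 3**
Reactants: 5 3-phenylpropanoyl chloride
Product: 6 N-methoxy-N-methyl-3-phenylpropanamide
Conditions: MeONHMe·HCl (1.1 equiv), Et3N (2.2 equiv), CH2Cl2, 0 °C to rt
Reagents that add atoms: N,O-dimethylhydroxylamine hydrochloride, CNOC.Cl
Why: Weinreb amide formation by N-acylation with an acid chloride, with Et3N taking up both equivalents of HCl.

**Step 4**
Reactants: 4 5-methoxy-2,2-dimethyl-1,3-benzodioxole; 6 N-methoxy-N-methyl-3-phenylpropanamide
Product: 8 1-(5-methoxy-2,2-dimethyl-1,3-benzodioxol-4-yl)-3-phenylpropan-1-one, via aryllithium 7 (not isolated)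
Conditions: 4, n-BuLi (1.1 equiv), THF, 0 °C; then 6, -78 °C to 0 °C; cold 1 M HCl quench
Reagents that add atoms: none
Why: Directed ortho-metalation removes the benzodioxole C4–H, which lies between OMe and ring oxygen O3 so that both coordinate lithium (as with 1,2,4-trimethoxybenzene and sesamol ethers), and the Weinreb chelate stops the addition at the ketone.

**Step 5**
Reactants: 8 1-(5-methoxy-2,2-dimethyl-1,3-benzodioxol-4-yl)-3-phenylpropan-1-one
Product: 9 1-(6-iodo-5-methoxy-2,2-dimethyl-1,3-benzodioxol-4-yl)-3-phenylpropan-1-one
Conditions: NIS (1.05 equiv), TFA (0.2 equiv), MeCN, 0 °C to rt, dark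
Reagents that add atoms: N-iodosuccinimide, O=C1CCC(=O)N1I
Why: Electrophilic aromatic iodination should go to C6, which is ortho to OMe, para to O3 and meta to the acyl group, whereas C7 is activated by one oxygen only and is para to the acyl group.

**Step 6**
Reactants: 10 phenylacetylene
Product: 12 tert-butyl 3-phenylprop-2-ynoate, via lithium phenylacetylide 11 (not isolated)
Conditions: n-BuLi (1.05 equiv), THF, -78 °C; Boc2O (1.1 equiv), -78 °C to rt; dilute HCl quench
Reagents that add atoms: di-tert-butyl dicarbonate, CC(C)(C)OC(=O)OC(=O)OC(C)(C)C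
Why: C-acylation of a lithium acetylide with Boc2O is a known one-step entry to tert-butyl alkynoates and brings in the future C2 carbonyl as an acid-labile ester.

**Step 7**
Reactants: 12 tert-butyl 3-phenylprop-2-ynoate
Product: 13 tert-butyl (E)-3-phenyl-2-(tributylstannyl)prop-2-enoate
Conditions: Bu3SnH (1.1 equiv), Pd(PPh3)4 (2 mol %), THF, 0 °C to rt
Reagents that add atoms: tributyltin hydride, CCCC[SnH](CCCC)CCCC
Why: Hydrostannation of alkynoates catalysed by zerovalent palladium is a syn addition that delivers hydride to the β-carbon and tin to the α-carbon, so tin ends trans to phenyl and the alkene geometry of the target is set here.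

**Step 8**
Reactants: 9 1-(6-iodo-5-methoxy-2,2-dimethyl-1,3-benzodioxol-4-yl)-3-phenylpropan-1-one; 13 tert-butyl (E)-3-phenyl-2-(tributylstannyl)prop-2-enoate
Product: 14 tert-butyl (Z)-2-[6-methoxy-2,2-dimethyl-7-(3-phenylpropanoyl)-1,3-benzodioxol-5-yl]-3-phenylprop-2-enoate
Conditions: Pd(PPh3)4 (5 mol %), CuI (20 mol %), CsF (2 equiv), DMF, 45 °C
Reagents that add atoms: none
Why: Stille coupling of an α-stannyl acrylate with an aryl iodide, accelerated by CuI/CsF, proceeds with retention at the vinyl carbon, so the aryl group takes the place of tin trans to phenyl.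

**Step 9**
Reactants: 14 tert-butyl (Z)-2-[6-methoxy-2,2-dimethyl-7-(3-phenylpropanoyl)-1,3-benzodioxol-5-yl]-3-phenylprop-2-enoate
Product: 15 (Z)-2-[4,5-dihydroxy-2-methoxy-3-(3-phenylpropanoyl)phenyl]-3-phenylprop-2-enoic acid
Conditions: TFA/CH2Cl2/H2O 10:10:1, rt, Ar
Reagents that add atoms: none
Why: Acidolysis removes the tert-butyl ester as isobutene and hydrolyses the catechol acetonide under the conditions used for acetonide-protected DOPA building blocks, while the methyl ether, ketone and alkene are inert to aqueous TFA.

**Step 10**
Reactants: 15 (Z)-2-[4,5-dihydroxy-2-methoxy-3-(3-phenylpropanoyl)phenyl]-3-phenylprop-2-enoic acid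
Product: 17 (3Z)-3-benzylidene-6,7-dihydroxy-4-methoxy-5-(3-phenylpropanoyl)-1-benzofuran-2(3H)-one, via ortho-quinone acid 16 (not isolated)
Conditions: PhI(OAc)2 (1.0 equiv), 1,1,1,3,3,3-hexafluoropropan-2-ol (HFIP)/CH2Cl2 1:3, 0.02 M, 4 Å MS, -20 °C to rt, Ar, dark
Reagents that add atoms: none
Why: Proposed new method: the trivalent iodine reagent exchanges a ligand at the free C7–OH (C6–OH is hydrogen-bonded to the ketone) and removes two electrons to give the 4-methoxy-ortho-quinone 16, in which HFIP hydrogen bonding makes C7a both the δ-terminus of the dienone C6(=O)–C5=C4–C3a=C7a and the β-carbon of an O-methylated para-quinone C4(=O+Me)–C3a=C7a, so the carboxyl oxygen on C3 adds there and loss of the C7a proton restores ring A as the 6,7-catechol of 17. The closest known reaction types are the oxidative cyclisation of catechol carboxylic acids through their ortho-quinones (dihydrocaffeic acid to dihydroesculetin, 3,4-dihydroxyphenylacetic acid to the 5,6-dihydroxybenzofuranone), which add 1,4, and the closure of 2-(2-hydroxyaryl)-1,4-benzoquinones to dibenzofuranols, which has the same ring geometry; new here are the vinylogous 1,6 mode and attack next to a catechol oxygen. Ring B closes in a 5-endo-trig mode (C3a=C7a lies inside the new ring), which should be tolerable because the acceptor is a strongly polarised, nearly cationic π system, rotation about C3a–C3 can swing the carboxyl group over the ring face, and rearomatisation makes the closure irreversible. No stereocentre remains, since the transient sp3 C7a is erased by enolisation, and the alkene geometry from step 7 is untouched and is also the stable one in 17 because the E form would press the phenyl ring against C4–OMe. The step needs C7a over ipso attack at C4, and this is secured because C7a is the only ring carbon bearing hydrogen, so an adduct at C4 cannot aromatise and reverts under the dry, mildly acidic conditions. Over-oxidation is limited by one equivalent of oxidant and by the new acyloxy group, which makes 17 harder to oxidise than 15, so any quinone of 17 should be reduced again by remaining 15.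

**Compound list**

1 | 2-hydroxy-4-methoxybenzaldehyde | COc1ccc(C=O)c(O)c1 | starting material
2 | 2-hydroxy-4-methoxyphenyl formate | COc1ccc(OC=O)c(O)c1 | intermediate
3 | 4-methoxybenzene-1,2-diol | COc1ccc(O)c(O)c1 | intermediate
4 | 5-methoxy-2,2-dimethyl-1,3-benzodioxole | COc1ccc2OC(C)(C)Oc2c1 | intermediate
5 | 3-phenylpropanoyl chloride | O=C(Cl)CCc1ccccc1 | starting material
6 | N-methoxy-N-methyl-3-phenylpropanamide | CON(C)C(=O)CCc1ccccc1 | intermediate
7 | (5-methoxy-2,2-dimethyl-1,3-benzodioxol-4-yl)lithium | COc1ccc2OC(C)(C)Oc2c1[Li] | intermediate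
8 | 1-(5-methoxy-2,2-dimethyl-1,3-benzodioxol-4-yl)-3-phenylpropan-1-one | COc1ccc2OC(C)(C)Oc2c1C(=O)CCc1ccccc1 | intermediate
9 | 1-(6-iodo-5-methoxy-2,2-dimethyl-1,3-benzodioxol-4-yl)-3-phenylpropan-1-one | COc1c(I)cc2OC(C)(C)Oc2c1C(=O)CCc1ccccc1 | intermediate
10 | phenylacetylene | C#Cc1ccccc1 | starting material
11 | lithium phenylacetylide | [Li]C#Cc1ccccc1 | intermediate
12 | tert-butyl 3-phenylprop-2-ynoate | CC(C)(C)OC(=O)C#Cc1ccccc1 | intermediate
13 | tert-butyl (E)-3-phenyl-2-(tributylstannyl)prop-2-enoate | CCCC[Sn](CCCC)(CCCC)/C(=C/c1ccccc1)C(=O)OC(C)(C)C | intermediate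
14 | tert-butyl (Z)-2-[6-methoxy-2,2-dimethyl-7-(3-phenylpropanoyl)-1,3-benzodioxol-5-yl]-3-phenylprop-2-enoate | COc1c(C(=O)CCc2ccccc2)c2OC(C)(C)Oc2cc1/C(=C/c1ccccc1)C(=O)OC(C)(C)C | intermediate
15 | (Z)-2-[4,5-dihydroxy-2-methoxy-3-(3-phenylpropanoyl)phenyl]-3-phenylprop-2-enoic acid | COc1c(C(=O)CCc2ccccc2)c(O)c(O)cc1/C(=C/c1ccccc1)C(=O)O | intermediate
16 | (Z)-2-[6-methoxy-3,4-dioxo-5-(3-phenylpropanoyl)cyclohexa-1,5-dien-1-yl]-3-phenylprop-2-enoic acid | COC1=C(C(=O)CCc2ccccc2)C(=O)C(=O)C=C1/C(=C/c1ccccc1)C(=O)O | intermediate
17 | (3Z)-3-benzylidene-6,7-dihydroxy-4-methoxy-5-(3-phenylpropanoyl)-1-benzofuran-2(3H)-one | COc1c(C(=O)CCc2ccccc2)c(O)c(O)c2c1/C(=C/c1ccccc1)C(=O)O2 | target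

**Step count**

Total step count: 10. Longest linear sequence: 7 (steps 1, 2, 4, 5, 8, 9, 10).

**Steps most likely to fail**

Step 10. The carboxyl oxygen may fail to reach C7a along the 5-endo trajectory. Ipso attack at C4 followed by loss of the methyl ether on work-up, capture of acetate, or oligomerisation of the quinone could then take over.
The fallback uses known chemistry, namely carboxylate-directed C–H activation/C–O cyclisation of arylacetic acids without α-hydrogen to benzofuranones. It sets out from 14.
- TMSOTf/2,6-lutidine in CH2Cl2 followed by water should remove only the tert-butyl group and give the ketal-protected (Z)-acid F1.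
- Pd(OAc)2 (10 mol %), N-Boc-valine (20 mol %), PhI(OAc)2, KOAc, t-BuOH, 80 °C should palladate the only ortho C–H (C7a) through a six-membered palladacycle of divalent palladium. Oxidation to tetravalent palladium and in-plane C–O reductive elimination would give the target's acetonide F2.
- TFA/CH2Cl2/H2O as in step 9 comes back to the route at 17.

Step 8. Slow transmetalation of the hindered α-stannyl acrylate may allow protodestannylation, cine substitution or erosion of the alkene geometry.
The fallback reverses the polarity of the partners. It sets out from 9 and 13 and returns at 14.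
- Miyaura borylation of 9 (B2pin2, PdCl2(dppf), KOAc, dioxane, 80 °C) should give the aryl pinacol boronate F3.
- Iododestannylation of 13 (I2, CH2Cl2, 0 °C, retention) should give tert-butyl (E)-2-iodo-3-phenylprop-2-enoate F4.
- Suzuki–Miyaura coupling of the two (PdCl2(dppf), K3PO4, dioxane/H2O, 60 °C) proceeds with retention and comes back at 14.

Step 4. The hindered aryllithium may enolise the Weinreb amide instead of adding to it, and the site of lithiation may not be fully controlled.
The fallback builds the ketone by a redox detour. It sets out from 4 and returns at 8.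
- 4 is lithiated as before and trapped with the non-enolisable electrophile DMF to give the crystalline aldehyde F5, at which stage positional isomers can be removed.
- Addition of 2-phenylethylmagnesium bromide (THF, 0 °C) should give the racemic carbinol F6.
- Dess–Martin periodinane (CH2Cl2, rt) comes back at 8.

**Further compounds**

F1 | step 10 | (Z)-2-[6-methoxy-2,2-dimethyl-7-(3-phenylpropanoyl)-1,3-benzodioxol-5-yl]-3-phenylprop-2-enoic acid | COc1c(C(=O)CCc2ccccc2)c2OC(C)(C)Oc2cc1/C(=C/c1ccccc1)C(=O)O
F2 | step 10 | 6,7-O-isopropylidene ketal (acetonide) of the target | COc1c(C(=O)CCc2ccccc2)c2OC(C)(C)Oc2c2c1/C(=C/c1ccccc1)C(=O)O2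
F3 | step 8 | 1-[5-methoxy-2,2-dimethyl-6-(4,4,5,5-tetramethyl-1,3,2-dioxaborolan-2-yl)-1,3-benzodioxol-4-yl]-3-phenylpropan-1-one | COc1c(B2OC(C)(C)C(C)(C)O2)cc2OC(C)(C)Oc2c1C(=O)CCc1ccccc1
F4 | step 8 | tert-butyl (E)-2-iodo-3-phenylprop-2-enoate | I/C(=C/c1ccccc1)C(=O)OC(C)(C)C
F5 | step 4 | 5-methoxy-2,2-dimethyl-1,3-benzodioxole-4-carbaldehyde | COc1ccc2OC(C)(C)Oc2c1C=O
F6 | step 4 | 1-(5-methoxy-2,2-dimethyl-1,3-benzodioxol-4-yl)-3-phenylpropan-1-ol (racemic) | COc1ccc2OC(C)(C)Oc2c1C(O)CCc1ccccc1
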